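Remark on the chemistry (assumption): the target is written without axial descriptors. Each biaryl axis has one ortho oxygen on one ring and only a peri hydrogen on the other, so both axes are taken as rotating at room temperature and no atroposelective step is planned. Locants are written as unit letter, hyphen, number (A-8a is C8a of unit A); labels without a hyphen (A1, A2 …) are compounds of the alternatives.

## Analysis of the target

The target is a linear trimer of 8-methoxynaphthalen-1-ol (units A, B, C, each numbered as a 1-naphthol). A-2 is bonded to B-4 and B-2 to C-4, so unit B is arylated both ortho and para to its hydroxyl. There is no stereocentre, and the two biaryl axes are treated as freely equilibrating, so the problem is one of regiochemistry only. The sensitive functions are the three electron-rich naphthols (A-4 and C-2 are unsubstituted), which invite oxidative coupling and quinone formation. Each unit also carries a peri oxygen pair whose hydroxyl and methoxy oxygens must stay distinguishable to the end. The difficulty is that three nearly identical units must be joined by two unsymmetrical ortho–para bonds, with halogenation and metalation sites on one unit hard to tell from those on the next. The strategy rests on the methoxy-bearing ring of unit A (A-4a, A-5, A-6, A-7, A-8, A-8a). It carries only the A-8 methoxy group, peri to the A-1 oxygen. That ring can therefore be added last, onto an A-4a≡A-8a aryne of a 2-arylphenol core, by a four-carbon diene with a methoxy group on one terminus. This also lets the crowded A-2–B-4 bond be made on a simple benzene ring.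

## Retrosynthetic reasoning

**22 ⇒ 21.** The three phenolic O–H bonds are traced back to three O–CH2OMe acetals. Free naphthols would oxidize and would quench organolithium and aryne intermediates. Using the same acetal on all three oxygens means one acid treatment at the end frees them, and that step must leave the three methyl ethers untouched.

**21 ⇒ 16 + 18.** The bonds A-8–A-8a and A-5–A-4a are cut. This ring is chosen because it is the only benzenoid ring of unit A with a single substituent, so its four carbons and its methoxy group map exactly onto pyrone 18. The cut turns the A-2–B-4 bond into a bond to a plain benzene ring. Forward, silyl triflate 16 must release aryne 19 by desilylative 1,2-elimination. Pyrone 18 must add with its C6 at A-4a and its methoxy-bearing C3 at A-8a. The bridged lactone 20 must then decarboxylate to the aromatic ring. Two C–C bonds and one ring are gained in one operation, with no stereocentre left.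

**16 ⇒ 15 ⇒ 14 ⇒ 12.** The S–O bond of the triflate leads back to phenol 15, the phenol to carbamate 14, and the C–Si bond of 14 to a C–H bond of 12 through aryllithium 13. Silicon must sit on the ring carbon between the two oxygens, which is the position that a carbamate and a MOM ether jointly activate for lithiation. The carbamate of 12 thus serves both as director and as mask for the future triflate oxygen.

**12 ⇒ 11 + 8.** The A-2–B-4 biaryl bond is cut to bromide 11 and boronate 8 (cross-coupling). The bromine of 9 already marks this carbon, para to one oxygen and ortho to the other. Carbamate 11 comes from 9 through 10, the hydroxyl para to bromine becoming the carbamate and the other the MOM ether.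

**8 ⇒ 7 ⇒ 6 + 4.** The C–B bond of 8 goes back to the C–Br bond of 7, and the B-2–C-4 bond of 7 is cut to dihalide 6 and boronate 4. Unit B is the only unit with two aryl bonds, and two different halogens in 6 let B-2 (iodide) couple first while B-4 (bromide) is held for the second coupling.

**6 and 4 ⇒ 2 ⇒ 1.** Both halves come from one bromonaphthol, 2, made from naphthol 1. Protection of 2 gives 3 and borylation gives 4 (unit C). Iodination of 2 ortho to the hydroxyl gives 5 and protection gives 6 (unit B). One para-selective halogenation thus supplies the C-4 handle of unit C and the B-4 handle of unit B.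

**18 ⇒ 17.** The O–CH3 bond of the pyrone is traced to the enolic hydroxyl of 17.

## Alternatives that were turned down

**Alternative 1:** The disconnection is the C-2=C-3 double bond of unit C.
- Precursor: the bis-allylic diol A2. Its benzene ring (the future methoxy ring of unit C) carries a secondary vinyl carbinol next to the methoxy group and, beside it, a tertiary vinyl carbinol that already bears unit B through B-2.
- Forward key step: ring-closing olefin metathesis closes the six-membered ring to the dihydronaphthalenediol A1 (a mixture of diastereomers). Acid then removes one molecule of water, and both stereocentres vanish as the ring becomes the C-4-arylated naphthol.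
- For: every carbon of unit C is placed by carbonyl chemistry, so there is no orientation to control. On this point it is stronger than the chosen route, whose key step depends on how 18 meets aryne 19. Metathesis to a six-membered ring is also a very dependable closure.
- Against: A2 needs a diaryl ketone wedged between the ortho and peri substituents of two rings, and a vinyl-metal reagent must add to it. The tertiary, doubly benzylic, allylic alcohol of A2 and A1 ionizes easily, so allylic transposition or premature elimination can intervene. The key step forms a single bond and sets two stereocentres only to destroy them. The 1,2,3-trisubstituted benzene with methoxy, formyl and acyl groups costs more steps than the four from 12 to 16.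
- Comparison: the chosen strategy forms two C–C bonds and delivers the finished aromatic ring directly, with no dehydration or redox adjustment.

**Alternative 2:** The disconnection is the A-1–A-2 bond of the phenol ring of unit A.
- Precursor: benzamide A4, an N,N-diethylbenzamide with a methoxy group ortho on one side and an (E)-3-arylallyl chain on the other, the aryl group being the B–C half attached through B-4.
- Forward key step: a lithium amide base removes a proton from the CH2 that is both benzylic and allylic. The 1,3-diarylallyl anion attacks the amide carbonyl through the terminus that carries unit B, the amine is expelled, and the ketone tautomerizes to naphthol A3 (A-1 hydroxyl free, units B and C as MOM ethers).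
- For: the benzamide fixes the A-1 oxygen and the A-8 methoxy group, so no orientation question arises. This is stronger than the chosen route on regiochemical certainty. It also gives the A-1 hydroxyl without a protecting group, and anionic closure of ortho-allyl benzamides to 1-naphthols is an established reaction type.
- Against: the attacking carbon bears a bulky 1-naphthyl-type group and must reach a tertiary amide flanked on both sides and twisted out of plane, the most hindered form of this closure. The allyl anion can be reprotonated at the other terminus to a styrene that no longer cyclizes. The B–C half must be elaborated at B-4 into a three-carbon allylic partner and joined to the benzamide with SN2 versus SN2′ control, which puts several steps on the most valuable fragment.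
- Comparison: the chosen route attaches the B–C half by a single cross-coupling of 8 with 11 and spends its functional-group steps on a small benzene ring.

**Alternative 3:** The disconnection is C-4–C-4a and C-1–C-8a, the phenol ring of unit C.
- Partners: 3-methoxybenzyne A7, released from the iodo triflate A6 by halogen–lithium exchange at low temperature, and the bis(trimethylsilyl) vinylketene acetal A8, whose C4 carries the A–B half through B-2.
- Forward key step: (4+2) addition across C1 and C4 of A8. The adduct loses a silanol on work-up and gives naphthol A5 (unit C hydroxyl free, units A and B as MOM ethers).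
- For: electronics and sterics point the same way. The nucleophilic C4 of A8, which also carries the bulky aryl group, bonds to the aryne carbon remote from the methoxy group, and the acetal carbon ends up beside it. On regiocontrol this is stronger than the chosen step, where the polar preference must overcome the steric one.
- Against: A8 is a moisture-sensitive ketene acetal that cannot be purified or stored. It must be generated from a 4-arylbutenoic acid built on the A–B half at B-2 in three or four steps. The valuable component is then the diene, used as limiting reagent under organolithium conditions. Its aryl-bearing terminus is twisted by the ortho MOM ether and the peri hydrogen, which slows the cycloaddition and lets A7 consume itself.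
- Comparison: in the chosen route the valuable fragment carries the aryne in a bench-stable form (16), the diene 18 is a small stable compound used in excess, and activation is neutral. Step counts are similar.

Key step: step 15

## Route

**Step 1**
Reactants: 1 8-methoxynaphthalen-1-ol
Product: 2 4-bromo-8-methoxynaphthalen-1-ol
Conditions: NBS (1.0 equiv), MeCN, −20 → 0 °C
Reagents that add atoms: N-bromosuccinimide, O=C1CCC(=O)N1Br
Why: Electrophilic aromatic bromination; the hydroxyl, hydrogen-bonded to the peri methoxy oxygen, is the strongest donor, and in a polar solvent NBS should attack its para position (C4) in preference to C2 and leave the methoxy ring alone.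

**Step 2**
Reactants: 2 4-bromo-8-methoxynaphthalen-1-ol
Product: 3 1-bromo-5-methoxy-4-(methoxymethoxy)naphthalene
Conditions: NaH, MOMCl, DMF, 0 °C → rt
Reagents that add atoms: chloromethyl methyl ether, COCCl
Why: Williamson-type O-alkylation of the sodium naphthoxide; a strong base is used because the hydroxyl is held in a peri hydrogen bond.

**Step 3**
Reactants: 3 1-bromo-5-methoxy-4-(methoxymethoxy)naphthalene
Product: 4 2-[5-methoxy-4-(methoxymethoxy)naphthalen-1-yl]-4,4,5,5-tetramethyl-1,3,2-dioxaborolane (unit C boronate)
Conditions: B2pin2, Pd(dppf)Cl2 (cat.), KOAc, 1,4-dioxane, 90 °C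
Reagents that add atoms: bis(pinacolato)diboron, CC1(C)OB(OC1(C)C)B1OC(C)(C)C(C)(C)O1
Why: Miyaura borylation of an aryl bromide; the acetal and the methyl ether are inert to acetate base.

**Step 4**
Reactants: 2 4-bromo-8-methoxynaphthalen-1-ol
Product: 5 4-bromo-2-iodo-8-methoxynaphthalen-1-ol
Conditions: NIS (1.05 equiv), TsOH·H2O (cat.), MeCN, 0 °C → rt
Reagents that add atoms: N-iodosuccinimide, O=C1CCC(=O)N1I
Why: Electrophilic iodination of a para-blocked phenol; C2 is the only remaining activated position of the hydroxyl-bearing ring.

**Step 5**
Reactants: 5 4-bromo-2-iodo-8-methoxynaphthalen-1-ol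
Product: 6 4-bromo-2-iodo-8-methoxy-1-(methoxymethoxy)naphthalene (unit B dihalide)
Conditions: NaH, MOMCl, DMF, 0 °C → rt
Reagents that add atoms: chloromethyl methyl ether, COCCl
Why: O-alkylation of the naphthoxide as in step 2; the small MOM group fits between the iodine and the peri methoxy group.

**Step 6**
Reactants: 6 4-bromo-2-iodo-8-methoxy-1-(methoxymethoxy)naphthalene; 4 unit C boronate
Product: 7 4-bromo-8-methoxy-1-(methoxymethoxy)-2-[5-methoxy-4-(methoxymethoxy)naphthalen-1-yl]naphthalene (B–C bromide)
Conditions: Pd(PPh3)4 (cat.), Na2CO3 (aq.), DME, 75 °C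
Reagents that add atoms: none
Why: Suzuki–Miyaura coupling; oxidative addition of zerovalent palladium to the C–I bond is much faster than to the C–Br bond with a triarylphosphine catalyst, so the B-2–C-4 bond should form while the B-4 bromide is kept.

**Step 7**
Reactants: 7 B–C bromide
Product: 8 2-{5-methoxy-4-(methoxymethoxy)-3-[5-methoxy-4-(methoxymethoxy)naphthalen-1-yl]naphthalen-1-yl}-4,4,5,5-tetramethyl-1,3,2-dioxaborolane (B–C boronate)
Conditions: B2pin2, Pd(dppf)Cl2 (cat.), KOAc, 1,4-dioxane, 95 °C
Reagents that add atoms: bis(pinacolato)diboron, CC1(C)OB(OC1(C)C)B1OC(C)(C)C(C)(C)O1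
Why: Miyaura borylation of the remaining 1-naphthyl bromide; no other carbon–halogen bond is present.

**Step 8**
Reactants: 9 4-bromoresorcinol (4-bromobenzene-1,3-diol)
Product: 10 4-bromo-3-hydroxyphenyl N,N-diethylcarbamate
Conditions: Et2NCOCl (1.0 equiv), K2CO3, MeCN, 50 °C
Reagents that add atoms: N,N-diethylcarbamoyl chloride, CCN(CC)C(=O)Cl
Why: O-carbamoylation of a phenoxide; the oxygen para to bromine is less hindered and more nucleophilic than the oxygen beside bromine, so under equilibrating carbonate conditions the mono-carbamate at that oxygen should predominate, as in known selective mono-alkylations and sulfonylations of this diol.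

**Step 9**
Reactants: 10 4-bromo-3-hydroxyphenyl N,N-diethylcarbamate
Product: 11 4-bromo-3-(methoxymethoxy)phenyl N,N-diethylcarbamate
Conditions: NaH, MOMCl, THF, 0 °C → rt
Reagents that add atoms: chloromethyl methyl ether, COCCl
Why: O-alkylation of the remaining phenoxide; a tertiary carbamate has no N–H and is stable to NaH.

**Step 10**
Reactants: 11 4-bromo-3-(methoxymethoxy)phenyl N,N-diethylcarbamate; 8 B–C boronate
Product: 12 3-(methoxymethoxy)-4-Ar-phenyl N,N-diethylcarbamate (Ar = 5-methoxy-4-(methoxymethoxy)-3-[5-methoxy-4-(methoxymethoxy)naphthalen-1-yl]naphthalen-1-yl, bonded through B-4)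
Conditions: Pd(OAc)2 (cat.), SPhos, K3PO4, toluene/H2O, 90 °C
Reagents that add atoms: none
Why: Suzuki–Miyaura coupling of a hindered 1-naphthyl boronate with an ortho-alkoxy aryl bromide, for which a dialkylbiarylphosphine ligand is the standard choice; the N,N-diethylcarbamate withstands hot aqueous phosphate, which an N–H carbamate would not.

**Step 11**
Reactants: 12 3-(methoxymethoxy)-4-Ar-phenyl N,N-diethylcarbamate
Product: 14 3-(methoxymethoxy)-4-Ar-2-(trimethylsilyl)phenyl N,N-diethylcarbamate, via aryllithium 13 (not isolated)
Conditions: s-BuLi, TMEDA, THF, −78 °C; then Me3SiCl, −78 °C → rt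
Reagents that add atoms: chlorotrimethylsilane, C[Si](C)(C)Cl; sec-butyllithium, [Li]C(C)CC (supplies the lithium of 13 only)
Why: Directed ortho-metalation; the hydrogen between the carbamate and the MOM ether is activated by both directing groups and should be removed first, and silylation at −78 °C forestalls the anionic ortho-Fries shift of the carbamoyl group.

**Step 12**
Reactants: 14 3-(methoxymethoxy)-4-Ar-2-(trimethylsilyl)phenyl N,N-diethylcarbamate
Product: 15 3-(methoxymethoxy)-4-Ar-2-(trimethylsilyl)phenol
Conditions: LiAlH4, THF, 0 → 60 °C; then aq. KNaC4H4O6 work-up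
Reagents that add atoms: none
Why: Hydride reduction of the aryl carbamate expels the phenoxide, the carbamoyl carbon leaving as the N-methyl amine; MOM ethers, methyl ethers and the aryl–silicon bond are inert to LiAlH4.

**Step 13**
Reactants: 15 3-(methoxymethoxy)-4-Ar-2-(trimethylsilyl)phenol
Product: 16 3-(methoxymethoxy)-4-Ar-2-(trimethylsilyl)phenyl trifluoromethanesulfonate
Conditions: PhNTf2, DBU, MeCN/CH2Cl2, rt
Reagents that add atoms: N-phenylbis(trifluoromethanesulfonimide), O=S(=O)(N(c1ccccc1)S(=O)(=O)C(F)(F)F)C(F)(F)F
Why: O-triflylation of an ortho-silyl phenoxide with a mild triflyl donor, the usual last step in making silyl aryl triflates; no acid is generated, so the MOM ethers survive.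

**Step 14**
Reactants: 17 3-hydroxy-2H-pyran-2-one
Product: 18 3-methoxy-2H-pyran-2-one
Conditions: MeI, K2CO3, acetone, 40 °C
Reagents that add atoms: iodomethane, CI
Why: O-methylation of the acidic enolic hydroxyl of the α-hydroxy pyrone.

**Step 15**
Reactants: 16 3-(methoxymethoxy)-4-Ar-2-(trimethylsilyl)phenyl trifluoromethanesulfonate; 18 3-methoxy-2H-pyran-2-one
Product: 21 8-methoxy-1-(methoxymethoxy)-2-Ar-naphthalene (tris-MOM ether of the target), via aryne 19 (not isolated), via bridged lactone 20 (not isolated)
Conditions: CsF (3 equiv), 18 (3 equiv), MeCN, 25 → 70 °C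
Reagents that add atoms: none
Why: Fluoride attacks silicon of 16 and the aryl anion expels triflate, giving aryne 19 with the triple bond A-4a≡A-8a. The inductively withdrawing A-1 oxygen distorts 19 so that A-4a, meta to oxygen, is the more electrophilic carbon. C6 of 18, the nucleophilic terminus of a diene that bears its donor methoxy group and its carbonyl at the other end, should bond there, while the methoxy-bearing C3 bonds to A-8a in an asynchronous concerted (4+2) addition. The bridged lactone 20 then loses CO2 by retro-(4+2) fragmentation, driven by aromatization, so the methoxy ring of unit A is closed and aromatic in the same flask. The closest known reaction type is the Diels–Alder reaction of arynes from silyl aryl triflates with 2-pyrones followed by decarboxylation to naphthalenes, and the orientation is argued from 3-alkoxyarynes with 2-alkoxyfurans. The one ring formed is closed intermolecularly by (4+2) cycloaddition through the bonds A-8–A-8a and A-5–A-4a, so no ring-closure geometry limits it. The two bridgehead stereocentres of 20 form as a racemate and both disappear on loss of CO2, so no stereocentre has to be controlled. The selectivity needed is the proximal orientation (methoxy next to the MOM-bearing carbon) over the distal one; it is secured only by the polarization from the A-1 alkoxy group, which must outweigh the steric pull toward the distal isomer.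

**Step 16**
Reactants: 21 8-methoxy-1-(methoxymethoxy)-2-Ar-naphthalene
Product: 22 2-[4-hydroxy-3-(4-hydroxy-5-methoxynaphthalen-1-yl)-5-methoxynaphthalen-1-yl]-8-methoxynaphthalen-1-ol (target)
Conditions: HCl (3 M in MeOH), THF, 45 °C, under Ar
Reagents that add atoms: none
Why: Acid-catalysed acetal exchange with methanol removes the three MOM groups; aryl methyl ethers are stable to these conditions, and exclusion of air protects the freed naphthols.

## Compound list

1 | 8-methoxynaphthalen-1-ol | COc1cccc2cccc(O)c12 | starting material
2 | 4-bromo-8-methoxynaphthalen-1-ol | COc1cccc2c(Br)ccc(O)c12 | intermediate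
3 | 1-bromo-5-methoxy-4-(methoxymethoxy)naphthalene | COCOc1ccc(Br)c2cccc(OC)c12 | intermediate
4 | 2-[5-methoxy-4-(methoxymethoxy)naphthalen-1-yl]-4,4,5,5-tetramethyl-1,3,2-dioxaborolane | COCOc1ccc(B3OC(C)(C)C(C)(C)O3)c2cccc(OC)c12 | intermediate
5 | 4-bromo-2-iodo-8-methoxynaphthalen-1-ol | COc1cccc2c(Br)cc(I)c(O)c12 | intermediate
6 | 4-bromo-2-iodo-8-methoxy-1-(methoxymethoxy)naphthalene | COCOc1c(I)cc(Br)c2cccc(OC)c12 | intermediate
7 | 4-bromo-8-methoxy-1-(methoxymethoxy)-2-[5-methoxy-4-(methoxymethoxy)naphthalen-1-yl]naphthalene | COCOc1c(-c3ccc(OCOC)c4c(OC)cccc34)cc(Br)c2cccc(OC)c12 | intermediate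
8 | 2-{5-methoxy-4-(methoxymethoxy)-3-[5-methoxy-4-(methoxymethoxy)naphthalen-1-yl]naphthalen-1-yl}-4,4,5,5-tetramethyl-1,3,2-dioxaborolane | COCOc1c(-c3ccc(OCOC)c4c(OC)cccc34)cc(B5OC(C)(C)C(C)(C)O5)c2cccc(OC)c12 | intermediate
9 | 4-bromoresorcinol (4-bromobenzene-1,3-diol) | Oc1ccc(Br)c(O)c1 | starting material
10 | 4-bromo-3-hydroxyphenyl N,N-diethylcarbamate | CCN(CC)C(=O)Oc1ccc(Br)c(O)c1 | intermediate
11 | 4-bromo-3-(methoxymethoxy)phenyl N,N-diethylcarbamate | CCN(CC)C(=O)Oc1ccc(Br)c(OCOC)c1 | intermediate
12 | 3-(methoxymethoxy)-4-Ar-phenyl N,N-diethylcarbamate (Ar = 5-methoxy-4-(methoxymethoxy)-3-[5-methoxy-4-(methoxymethoxy)naphthalen-1-yl]naphthalen-1-yl) | COCOc1c(-c2cc(-c3ccc(OCOC)c4c(OC)cccc34)c(OCOC)c3c(OC)cccc23)ccc(OC(=O)N(CC)CC)c1 | intermediate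
13 | 2-lithio derivative of 12, lithium between the carbamate and MOM oxygens (not isolated) | COCOc1c(-c2cc(-c3ccc(OCOC)c4c(OC)cccc34)c(OCOC)c3c(OC)cccc23)ccc(OC(=O)N(CC)CC)c1[Li] | intermediate
14 | 3-(methoxymethoxy)-4-Ar-2-(trimethylsilyl)phenyl N,N-diethylcarbamate | COCOc1c(-c2cc(-c3ccc(OCOC)c4c(OC)cccc34)c(OCOC)c3c(OC)cccc23)ccc(OC(=O)N(CC)CC)c1[Si](C)(C)C | intermediate
15 | 3-(methoxymethoxy)-4-Ar-2-(trimethylsilyl)phenol | COCOc1c(-c2cc(-c3ccc(OCOC)c4c(OC)cccc34)c(OCOC)c3c(OC)cccc23)ccc(O)c1[Si](C)(C)C | intermediate
16 | 3-(methoxymethoxy)-4-Ar-2-(trimethylsilyl)phenyl trifluoromethanesulfonate | COCOc1c(-c2cc(-c3ccc(OCOC)c4c(OC)cccc34)c(OCOC)c3c(OC)cccc23)ccc(OS(=O)(=O)C(F)(F)F)c1[Si](C)(C)C | intermediate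
17 | 3-hydroxy-2H-pyran-2-one | O=C1OC=CC=C1O | starting material
18 | 3-methoxy-2H-pyran-2-one | COC1=CC=COC1=O | intermediate
19 | 3-(methoxymethoxy)-4-Ar-benzyne, triple bond A-4a≡A-8a (not isolated) | COCOC1=C(c2cc(-c3ccc(OCOC)c4c(OC)cccc34)c(OCOC)c3c(OC)cccc23)C=CC#C1 | intermediate
20 | benzo-fused 2-oxabicyclo[2.2.2]octadienone, methoxy bridgehead on A-8a (racemic, one enantiomer written; not isolated) | CO[C@]12C=C[C@H](OC1=O)c1ccc(-c3cc(-c4ccc(OCOC)c5c(OC)cccc45)c(OCOC)c4c(OC)cccc34)c(OCOC)c12 | intermediate
21 | 8-methoxy-1-(methoxymethoxy)-2-Ar-naphthalene (tris-MOM ether of the target) | COCOc1c(-c2cc(-c3ccc(OCOC)c4c(OC)cccc34)c(OCOC)c3c(OC)cccc23)ccc2cccc(OC)c12 | intermediate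
22 | 2-[4-hydroxy-3-(4-hydroxy-5-methoxynaphthalen-1-yl)-5-methoxynaphthalen-1-yl]-8-methoxynaphthalen-1-ol | COc1cccc2ccc(-c3cc(-c4ccc(O)c5c(OC)cccc45)c(O)c4c(OC)cccc34)c(O)c12 | target

## Step count and least certain steps

Total: 16 steps. Longest linear sequence: 11 steps (1, 4, 5, 6, 7, 10, 11, 12, 13, 15, 16, from 1 to 22).

**Step 15 (key step).** The pyrone may add in the reversed orientation, with the methoxy-bearing carbon bonding to A-4a, so that the methoxy group ends up at A-5. A single alkoxy group polarizes the aryne only moderately, and the MOM ether, pressed toward A-8a by the neighbouring naphthyl group, adds steric bias for the distal mode. Fluoride-induced S–O cleavage of the triflate and trapping of the aryne by the naphthalene rings could also lower the return. Fallback: give up the annulation and bring in unit A as a whole, setting out from 1 and 7. Naphthol 1 is converted with NaH and MOMCl into 8-methoxy-1-(methoxymethoxy)naphthalene F1. This is lithiated ortho to the MOM ether (n-BuLi, TMEDA) and quenched with 2-isopropoxy-4,4,5,5-tetramethyl-1,3,2-dioxaborolane to give 2-[8-methoxy-1-(methoxymethoxy)naphthalen-2-yl]-4,4,5,5-tetramethyl-1,3,2-dioxaborolane F2. Suzuki coupling of F2 with bromide 7 (Pd(OAc)2, SPhos, K3PO4) comes back to the route at 21.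

**Step 8.** Discrimination between the two hydroxyls may be poor, and double carbamoylation can occur, because the carbamoyl chloride reacts slowly and the two phenoxides differ only moderately. Fallback: from 9, silylate with iPr3SiCl and imidazole, where the bulky silyl group should go to the unhindered oxygen and give 2-bromo-5-[(triisopropylsilyl)oxy]phenol F3. MOM protection gives [4-bromo-3-(methoxymethoxy)phenoxy]triisopropylsilane F4, and Bu4NF releases 4-bromo-3-(methoxymethoxy)phenol F5. Carbamoylation of F5 (NaH, Et2NCOCl) comes back to the route at 11.

**Step 6.** Chemoselectivity may erode: slow transmetalation of the hindered boronate 4 lets oxidative addition at the bromide of 6 or 7 compete, giving over-arylation. Fallback: use a chloride at B-4, setting out from 1. Chlorination with N-chlorosuccinimide gives 4-chloro-8-methoxynaphthalen-1-ol F6, iodination gives 4-chloro-2-iodo-8-methoxynaphthalen-1-ol F7, and MOM protection gives 4-chloro-2-iodo-8-methoxy-1-(methoxymethoxy)naphthalene F8. Coupling with 4 then occurs at iodide only and gives 4-chloro-8-methoxy-1-(methoxymethoxy)-2-[5-methoxy-4-(methoxymethoxy)naphthalen-1-yl]naphthalene F9. Borylation of the aryl chloride with a catalyst suited to chlorides (Pd2(dba)3, XPhos, B2pin2, KOAc) comes back to the route at 8.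

**Step 11.** Lithiation may occur at other sites of the large substrate (C-2 ortho to the MOM ether, positions ortho to methoxy groups), or the carbamoyl group may migrate if the anion warms. Fallback: silylate the small fragment before the coupling, setting out from 11. LiN(iPr)2 in the presence of Me3SiCl (in situ quench, THF, −78 °C), a base that does not exchange the bromide, gives 4-bromo-3-(methoxymethoxy)-2-(trimethylsilyl)phenyl N,N-diethylcarbamate F10. Suzuki coupling of F10 with 8 comes back to the route at 14.

**Step 10.** Protodeboronation of the electron-rich, peri-hindered boronate 8 may outrun transmetalation. Fallback: reverse the polarity, setting out from 11 and 7. Miyaura borylation of 11 gives 3-(methoxymethoxy)-4-(4,4,5,5-tetramethyl-1,3,2-dioxaborolan-2-yl)phenyl N,N-diethylcarbamate F11. Coupling of F11 with bromide 7 comes back to the route at 12 and makes step 7 unnecessary.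

## Further compounds

F1 | step 15 | 8-methoxy-1-(methoxymethoxy)naphthalene | COCOc1cccc2cccc(OC)c12
F2 | step 15 | 2-[8-methoxy-1-(methoxymethoxy)naphthalen-2-yl]-4,4,5,5-tetramethyl-1,3,2-dioxaborolane | COCOc1c(B3OC(C)(C)C(C)(C)O3)ccc2cccc(OC)c12
F3 | step 8 | 2-bromo-5-[(triisopropylsilyl)oxy]phenol | CC(C)[Si](Oc1ccc(Br)c(O)c1)(C(C)C)C(C)C
F4 | step 8 | [4-bromo-3-(methoxymethoxy)phenoxy]triisopropylsilane | COCOc1cc(O[Si](C(C)C)(C(C)C)C(C)C)ccc1Br
F5 | step 8 | 4-bromo-3-(methoxymethoxy)phenol | COCOc1cc(O)ccc1Br
F6 | step 6 | 4-chloro-8-methoxynaphthalen-1-ol | COc1cccc2c(Cl)ccc(O)c12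
F7 | step 6 | 4-chloro-2-iodo-8-methoxynaphthalen-1-ol | COc1cccc2c(Cl)cc(I)c(O)c12
F8 | step 6 | 4-chloro-2-iodo-8-methoxy-1-(methoxymethoxy)naphthalene | COCOc1c(I)cc(Cl)c2cccc(OC)c12
F9 | step 6 | 4-chloro-8-methoxy-1-(methoxymethoxy)-2-[5-methoxy-4-(methoxymethoxy)naphthalen-1-yl]naphthalene | COCOc1c(-c3ccc(OCOC)c4c(OC)cccc34)cc(Cl)c2cccc(OC)c12
F10 | step 11 | 4-bromo-3-(methoxymethoxy)-2-(trimethylsilyl)phenyl N,N-diethylcarbamate | CCN(CC)C(=O)Oc1ccc(Br)c(OCOC)c1[Si](C)(C)C
F11 | step 10 | 3-(methoxymethoxy)-4-(4,4,5,5-tetramethyl-1,3,2-dioxaborolan-2-yl)phenyl N,N-diethylcarbamate | CCN(CC)C(=O)Oc1ccc(B2OC(C)(C)C(C)(C)O2)c(OCOC)c1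
A1 | alternative 1 | 4-aryl-8-methoxy-1,4-dihydronaphthalene-1,4-diol, aryl = unit B through B-2 carrying unit A (mixture of diastereomers) | COc1cccc2c1C(O)C=CC2(O)c1cc(-c3ccc4cccc(OC)c4c3OCOC)c3cccc(OC)c3c1OCOC
A2 | alternative 1 | bis-allylic diol, 1-[2-(1-aryl-1-hydroxyprop-2-enyl)-6-methoxyphenyl]prop-2-en-1-ol (mixture of diastereomers) | COc1cccc(C(O)(C=C)c2cc(-c3ccc4cccc(OC)c4c3OCOC)c3cccc(OC)c3c2OCOC)c1C(O)C=C
A3 | alternative 2 | trimer with the unit A hydroxyl free and units B and C as MOM ethers | COc1cccc2ccc(-c3cc(-c4ccc(OCOC)c5c(OC)cccc45)c(OCOC)c4c(OC)cccc34)c(O)c12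
A4 | alternative 2 | N,N-diethyl-2-methoxy-6-[(E)-3-arylprop-2-enyl]benzamide, aryl = B–C half through B-4 | CCN(CC)C(=O)c1c(OC)cccc1C/C=C/c1cc(-c2ccc(OCOC)c3c(OC)cccc23)c(OCOC)c2c(OC)cccc12
A5 | alternative 3 | trimer with the unit C hydroxyl free and units A and B as MOM ethers | COc1cccc2c(-c3cc(-c4ccc5cccc(OC)c5c4OCOC)c4cccc(OC)c4c3OCOC)ccc(O)c12
A6 | alternative 3 | 2-iodo-3-methoxyphenyl trifluoromethanesulfonate | COc1cccc(OS(=O)(=O)C(F)(F)F)c1I
A7 | alternative 3 | 3-methoxybenzyne | COC1=CC=CC#C1
A8 | alternative 3 | (E)-4-aryl-1,1-bis(trimethylsilyloxy)buta-1,3-diene, aryl = A–B half through B-2 | C[Si](C)(C)OC(O[Si](C)(C)C)=C/C=C/c1cc(-c2ccc3cccc(OC)c3c2OCOC)c2cccc(OC)c2c1OCOC
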